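Assumption: 1H,1'H-3,3'-biindole (1) is treated as a purchasable catalogue compound, and the C3–C3' axis of the target, which carries no descriptor, is treated as having no fixed configuration.

## Structural features

The target 10 is 2,2',6,6'-tetrabromo-1H,1'H-3,3'-biindole. It consists of two identical indole units, each a pyrrole ring A (N1, C2, C3, C3a, C7a) fused to a benzo ring B (C3a, C4 to C7, C7a), joined by the single bond C3–C3'. The molecule has twofold symmetry, so every operation can be run on both halves at once. It has no stereocentre, and therefore no adjacent stereocentres to relate.

The fragile parts are the two N–H 2-bromoindole units, which are sensitive to acid, light and hydrolysis, and the electron-rich biindole core, which is easily oxidised. The four C–Br bonds also rule out zerovalent palladium or alkyllithium reagents late in the route.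

The two kinds of bromine are not equally hard to place. C2 and C2' are the innately nucleophilic positions of a 3-substituted N–H indole and accept electrophilic bromine readily. C6 and C6' are not reached by electrophilic substitution of an indole, which goes to the pyrrole ring first and then to C5. That is the real difficulty.

The key step exploits the steric map of the N1-silylated biindole. The N1–Si(iPr)3 group covers C2–H and C7–H, and the C3–C3' aryl bond covers C2–H and the peri C4–H. Only C5–H and C6–H of ring B stay open, and C6–H is the farther from the twisted C3 aryl group and lies meta to N1. Because C5–H is almost as open, selectivity between C5 and C6 is the point to watch.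

## Logic of the disconnections

**10 to 8 and 9.** The C2–Br and C2'–Br bonds are cut first. They belong to the most fragile function of 10 and sit at the positions that the indole nitrogen lone pair activates, so they can be made last by plain electrophilic substitution with nothing else competing. This removes two of the four halogens and all the sensitive 2-bromoindole character. The forward step needs free N–H groups, exactly two equivalents of 9, cold anhydrous conditions, and benzo rings that stay inert.

**8 to 7.** The two N–H bonds are traced back to N–Si bonds. The silyl groups are the steric control elements of the key step and must leave before the C2 bromination, which depends on the free nitrogen lone pair. Nothing is simplified in the skeleton, but the steps are ordered correctly. The forward cleavage by a fluoride source must break N–Si and leave the C–Br bonds untouched.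

**7 to 3, 4 and 5, through 6.** The C6–Br and C6'–Br bonds are cut, each by way of a C6–B bond in the transient 6. These bonds cannot be made by electrophilic chemistry, but a sterically governed C–H metalation can pick C6 out. Cutting here returns to the unfunctionalised symmetric core and removes the last two halogens. The forward step must functionalise C6 and not C5 on both rings, must leave C2, C4 and C7 alone, must go to completion on both halves, and must exchange boron for bromine at the same carbon without oxidising the core or stripping silicon.

**3 to 1 and 2.** The two N–Si bonds are cut to give the parent biindole and the silyl chloride. The bulky silyl group is needed only as a removable shield, and this leads back to two purchasable materials. The forward step must silylate both nitrogens completely, since a half-protected molecule would borylate at C2.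

## Other disconnections considered

**Alternative 1:** The C2–Br bonds of 10 are traced back to lactam carbonyls in racemic (3S,3'S)-6,6'-dibromo-3,3'-bioxindole A1. A1 is then cut at N1–C2, C2–C3, C2'–C3' and N1'–C2', so that both C2 carbons come from CO and the C3–C3' bond is the former double bond of (E)-2,2'-diamino-4,4'-dibromostilbene A2.

- *Forward key step:* A2 is carbonylated under Pd(O2CCF3)2 (divalent palladium) with benzoquinone as terminal oxidant. A carbamoylpalladium species adds across the alkene, the benzylic alkylpalladium inserts a second CO, and the other aniline nitrogen captures the acylpalladium. POBr3 would then convert both lactams into 2-bromoindoles.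
- *In favour:* The C6 bromines are fixed by the building block, which is better than the chosen plan, where C6 against C5 is decided in the flask. The C2 bromines replace oxygen, so no electrophilic bromination of an oxidisable biindole is needed, which is also better. The configuration of A1 is irrelevant because aromatisation erases both stereocentres.
- *Against:* Free anilines under oxidative carbonylation tend to give ureas. An ortho-vinylaniline can cyclise directly by Hegedus-type aminopalladation to an indole without taking up CO. The benzylic alkylpalladium has a β-hydrogen at C3 and can eliminate instead of inserting CO. Each turnover passes through zerovalent palladium in the presence of two aryl bromides. A2 is not a catalogue compound and would need about three steps, an olefination of two 4-bromo-2-nitroaryl fragments and a chemoselective nitro reduction.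
- *Comparison:* On structure the alternative is the better plan. On mechanism the chosen plan is safer, because it uses two well-understood catalytic events and not a four-bond cascade with several known exits. On step economy the two are about equal, roughly five steps against four.

**Alternative 2:** The C2–Br bonds of 10 are traced back to C2–SiMe3 bonds in 6,6'-dibromo-2,2'-bis(trimethylsilyl)-1H,1'H-3,3'-biindole A3. A3 is cut at C3–C3a and N1–C2 in both rings, giving two molecules of 5-bromo-2-iodoaniline A4 and 1,4-bis(trimethylsilyl)buta-1,3-diyne A5.

- *Forward key step:* A double Larock annulation under Pd(OAc)2, LiCl and Na2CO3 in DMF. Zerovalent palladium formed in the flask inserts into the C–I bond of A4, the aryl group adds to the alkyne carbon remote from silicon, and the nitrogen closes the ring on the silyl-bearing carbon. The sequence then repeats on the second alkyne. Ipso-bromodesilylation of A3 with 9 would give 10.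
- *In favour:* Both components are purchasable. Both kinds of bromine are regiodefined, C6 by A4 and C2 by the silicon marker. The route has two steps, so on step economy and on regiochemical certainty it is better than the chosen plan.
- *Against:* The catalyst must discriminate C–I from C–Br at the temperature a hindered alkyne demands. The usual rule that the bulkier alkyne substituent ends at C2 is clear in the first annulation (silyl against alkynyl) but not in the second, where silicon competes with a bulky 2-silylindol-3-yl group; a 2,3'-linked isomer or a stall at the mono-indole is plausible. N–H 2-trimethylsilylindoles also lose silicon easily in hot carbonate and DMF, which would remove the C2 marker before the last step.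
- *Comparison:* On structure the alternative is equal or better. On mechanism its key step is less secure than the chosen one. On step economy it is clearly better, two steps against four.

**Alternative 3:** 6,6'-Dibromo-1,1'-bis(trifluoroacetyl)-3,3'-biindole A6 is cut at C3–C3a and C3'–C3a'. This gives 1,4-bis[N-(3-bromophenyl)-2,2,2-trifluoroacetamido]butane-2,3-dione A7, whose diketone bond is the future C3–C3' bond and whose methylene carbons become C2 and C2'.

- *Forward key step:* A twofold Bischler-type cyclodehydration in hot polyphosphoric acid. Each activated ketone carbon attacks the N-aryl ring ortho to nitrogen and para to bromine, and loss of water aromatises each pyrrole ring. Removal of the two trifluoroacetyl groups from A6 with K2CO3 in methanol would give 8, where this plan joins the chosen route before step 4.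
- *In favour:* No precious metal is needed. The C3–C3' bond comes ready-made in a four-carbon unit. The endgame is identical to the chosen one, so the two plans are equal there.
- *Against:* Each closure can occur para or ortho to bromine, giving the 6-bromo or the 4-bromo ring, and two independent closures are needed. After the first closure the remaining ketone is conjugated with the new indole and is less electrophilic, so the second closure needs harsher conditions, under which a 1,2-dicarbonyl compound and the trifluoroacetamides may degrade. A7 must be made from 3-bromoaniline A8 and 1,4-dibromobutane-2,3-dione A9 by double N-alkylation and acylation; the weakly nucleophilic aniline can condense at the carbonyl groups instead.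
- *Comparison:* On structure the two plans are equal, since neither fixes the benzo-ring regiochemistry by construction. On mechanism the chosen plan is milder and better precedented. On step economy the alternative is one step longer, five against four, but equal or better on reagent cost.

Key step: step 2

## Route

Step 1
Reactants: 1 1H,1'H-3,3'-biindole; 2 chlorotriisopropylsilane
Product: 3 1,1'-bis(triisopropylsilyl)-1H,1'H-3,3'-biindole
Conditions: NaH (2.5 equiv), THF, 0 °C; then 2 (2.4 equiv), 0 °C to rt, N2
Reagents that add atoms: chlorotriisopropylsilane, CC(C)[Si](Cl)(C(C)C)C(C)C
Why: N-silylation of an indolyl anion: NaH deprotonates both N–H groups irreversibly and each sodium indolide attacks the silyl chloride at nitrogen. C3 is already substituted and the two halves react independently, so the bis-silyl compound should be the only product once excess base and 2 are used.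

Step 2
Reactants: 3 1,1'-bis(triisopropylsilyl)-1H,1'H-3,3'-biindole; 4 bis(pinacolato)diboron; 5 copper dibromide
Product: 7 6,6'-dibromo-1,1'-bis(triisopropylsilyl)-1H,1'H-3,3'-biindole, via bis-silyl biindole bis(pinacolboronate) 6 (not isolated)
Conditions: 4 (3 equiv), [Ir(OMe)(cod)]2 (cat.), 1,10-phenanthroline (cat.), HBpin (cat.), hexane, 80 °C; evaporate; then 5 (8 equiv), MeOH/H2O/THF, 80 °C
Reagents that add atoms: copper dibromide, Br[Cu]Br (the two bromine atoms of 7); bis(pinacolato)diboron, CC1(C)OB(B2OC(C)(C)C(C)(C)O2)OC1(C)C (the boryl groups of intermediate 6 only)
Why: [Ir(OMe)(cod)]2 (monovalent iridium), 1,10-phenanthroline and 4, with a trace of HBpin to start the cycle, give the tris(boryl) complex Ir(phen)(Bpin)3 (trivalent iridium), which cleaves the most accessible arene C–H bond by oxidative addition to a pentavalent iridium aryl hydride and releases the aryl boronate by C–B reductive elimination; in the second stage the boronate transmetalates to divalent copper, a second CuBr2 oxidises the arylcopper to trivalent copper, and C–Br reductive elimination puts bromine on the carbon that carried boron. The closest known reaction types are the C6-selective iridium borylation of 1-triisopropylsilyl-3-substituted indoles and the one-flask iridium borylation and CuBr2 bromodeboronation of arenes, used here on two equivalent rings of one molecule. No ring is closed and no stereocentre is created; the step forms the C6–B and C6'–B bonds of 6 and turns them into the C6–Br and C6'–Br bonds of 7. The selectivity needed is C6 over C5 on each benzo ring with no attack at C2, C4 or C7: the N1–Si(iPr)3 group flanks C2–H and C7–H, the C3–C3' aryl bond flanks C2–H and the peri C4–H, and of the two bonds left C6–H is farther from the twisted C3 aryl group and is meta, not para, to the nitrogen donor, hence less electron-rich and faster to metalate. Once a ring carries boron at C6, its neighbours C5 and C7 are ortho to a substituent, so over-borylation is self-limiting and an excess of 4 can drive both rings to completion. The copper stage is ipso-specific because only the C–B bond transmetalates, the silyl groups keep the pyrrole C2 positions shielded from CuBr2, and the minor C5 isomers are to be removed from the twofold-symmetric 7 by crystallisation or chromatography.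

Step 3
Reactants: 7 6,6'-dibromo-1,1'-bis(triisopropylsilyl)-1H,1'H-3,3'-biindole
Product: 8 6,6'-dibromo-1H,1'H-3,3'-biindole
Conditions: Bu4NF (2.4 equiv), THF, 0 °C to rt; H2O work-up
Reagents that add atoms: none
Why: Fluoride-mediated N-desilylation: fluoride adds to silicon and the pentacoordinate silicate expels the indolide, a good leaving group, which is protonated on work-up. Aryl bromides are inert to Bu4NF under these conditions.

Step 4
Reactants: 8 6,6'-dibromo-1H,1'H-3,3'-biindole; 9 N-bromosuccinimide
Product: 10 2,2',6,6'-tetrabromo-1H,1'H-3,3'-biindole
Conditions: 9 (2.05 equiv), THF, −78 °C to 0 °C, dark, N2; aq. Na2S2O3/NaHCO3 work-up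
Reagents that add atoms: N-bromosuccinimide, O=C1CCC(=O)N1Br
Why: Electrophilic aromatic bromination of a 3-substituted N–H indole: the enamine carbon C3 takes up electrophilic bromine from 9 to give a 3-bromoindolenine, bromine shifts to C2 and loss of the C2 proton restores the indole, so each half ends as its 2-bromide. The benzo rings are deactivated by their C6 bromines and should not compete when two equivalents are used cold and in the dark.

## Compound list

1 | 1H,1'H-3,3'-biindole | c1ccc2c(c1)c(-c1c[nH]c3ccccc13)c[nH]2 | starting material
2 | chlorotriisopropylsilane | CC(C)[Si](Cl)(C(C)C)C(C)C | starting material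
3 | 1,1'-bis(triisopropylsilyl)-1H,1'H-3,3'-biindole | CC(C)[Si](C(C)C)(C(C)C)n1cc(-c2cn([Si](C(C)C)(C(C)C)C(C)C)c3ccccc23)c2ccccc21 | intermediate
4 | bis(pinacolato)diboron | CC1(C)OB(B2OC(C)(C)C(C)(C)O2)OC1(C)C | starting material
5 | copper dibromide | Br[Cu]Br | starting material
6 | 6,6'-bis(4,4,5,5-tetramethyl-1,3,2-dioxaborolan-2-yl)-1,1'-bis(triisopropylsilyl)-1H,1'H-3,3'-biindole | CC(C)[Si](C(C)C)(C(C)C)n1cc(-c2cn([Si](C(C)C)(C(C)C)C(C)C)c3cc(B4OC(C)(C)C(C)(C)O4)ccc23)c2ccc(B3OC(C)(C)C(C)(C)O3)cc21 | intermediate (not isolated)
7 | 6,6'-dibromo-1,1'-bis(triisopropylsilyl)-1H,1'H-3,3'-biindole | CC(C)[Si](C(C)C)(C(C)C)n1cc(-c2cn([Si](C(C)C)(C(C)C)C(C)C)c3cc(Br)ccc23)c2ccc(Br)cc21 | intermediate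
8 | 6,6'-dibromo-1H,1'H-3,3'-biindole | Brc1ccc2c(-c3c[nH]c4cc(Br)ccc34)c[nH]c2c1 | intermediate
9 | N-bromosuccinimide | O=C1CCC(=O)N1Br | starting material
10 | 2,2',6,6'-tetrabromo-1H,1'H-3,3'-biindole | Brc1ccc2c(-c3c(Br)[nH]c4cc(Br)ccc34)c(Br)[nH]c2c1 | target

## Step count and risks

Total step count: 4 steps. Longest linear sequence: 4 steps, from 1 to 10.

**Step 2 (key step).**
- *What may go wrong:* The most likely failure is erosion of C6 against C5 regiocontrol. Two independent C–H activations must both go the right way, and mixed 5,6'-isomers would be hard to separate from 7. In the copper stage, protodeboronation may compete with transmetalation. The HBr formed may strip the N-silyl groups and expose the electron-rich pyrrole rings to oxidation by CuBr2.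
- *Fallback:* Give up the late C–H functionalisation and bring both C6 bromines in with the building block. The fallback sets out from 2 and returns at 7, before step 3.
  - Purchased 6-bromo-1H-indole F1 is N-silylated with NaH and 2 in THF to give 6-bromo-1-(triisopropylsilyl)-1H-indole F2.
  - N-Iodosuccinimide in THF at low temperature iodinates C3, the only open nucleophilic position of an N-silyl indole, to give 6-bromo-3-iodo-1-(triisopropylsilyl)-1H-indole F3.
  - Half of F3 undergoes iodine–magnesium exchange with iPrMgCl·LiCl at −20 °C, where C–I exchanges far faster than C–Br. Trapping with 2-isopropoxy-4,4,5,5-tetramethyl-1,3,2-dioxaborolane gives 6-bromo-3-(4,4,5,5-tetramethyl-1,3,2-dioxaborolan-2-yl)-1-(triisopropylsilyl)-1H-indole F4.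
  - Suzuki–Miyaura coupling of F3 with F4 under Pd(PPh3)4 (zerovalent palladium) and aqueous K3PO4 in dioxane at about 60 °C, where oxidative addition into C–I outpaces that into C–Br, gives 7.

**Step 4.**
- *What may go wrong:* The 3-bromoindolenine intermediates may be diverted, either by hydrolysis with adventitious water to oxindoles or by oxidative coupling of the electron-rich biindole. A third bromination at C5 is possible if local excess of 9 builds up.
- *Fallback:* Replace electrophilic substitution by directed metalation. The fallback sets out from 8 and returns at 10.
  - Boc2O with catalytic 4-(dimethylamino)pyridine in MeCN gives di-tert-butyl 6,6'-dibromo-1H,1'H-[3,3'-biindole]-1,1'-dicarboxylate F5.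
  - LiN(iPr)2 (2.5 equiv) in THF at −78 °C removes both C2 protons by carbamate-directed lithiation; the amide base does not exchange aryl bromides. 1,2-Dibromo-1,1,2,2-tetrachloroethane then transfers bromine to both carbanions to give di-tert-butyl 2,2',6,6'-tetrabromo-1H,1'H-[3,3'-biindole]-1,1'-dicarboxylate F6.
  - K2CO3 in MeOH/THF at room temperature removes both carbamates and gives 10.

**Step 1.**
- *What may go wrong:* The second silylation may be incomplete because the mono-silylated sodium salt is poorly soluble. The biindole dianion may be oxidised by air. The supply of 1 may also fail.
- *Fallback:* Assemble the C3–C3' bond from two silylated halves. The fallback sets out from 2 and 9 and returns at 3, before step 2.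
  - Purchased 1H-indole F7 is silylated with NaH and 2 in THF to give 1-(triisopropylsilyl)-1H-indole F8.
  - 9 in THF at −78 °C brominates C3 to give 3-bromo-1-(triisopropylsilyl)-1H-indole F9.
  - Half of F9 undergoes bromine–lithium exchange with t-BuLi (2 equiv) in THF at −78 °C; the bulky silyl group prevents migration of the 3-lithio species. Trapping with 2-isopropoxy-4,4,5,5-tetramethyl-1,3,2-dioxaborolane gives 3-(4,4,5,5-tetramethyl-1,3,2-dioxaborolan-2-yl)-1-(triisopropylsilyl)-1H-indole F10.
  - Suzuki–Miyaura coupling of F9 with F10 under Pd(dppf)Cl2 (divalent palladium precatalyst) and K3PO4 in dioxane/H2O at 80 °C gives 3.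

## Further compounds

F1 | step 2 | 6-bromo-1H-indole | Brc1ccc2cc[nH]c2c1
F2 | step 2 | 6-bromo-1-(triisopropylsilyl)-1H-indole | CC(C)[Si](C(C)C)(C(C)C)n1ccc2ccc(Br)cc21
F3 | step 2 | 6-bromo-3-iodo-1-(triisopropylsilyl)-1H-indole | CC(C)[Si](C(C)C)(C(C)C)n1cc(I)c2ccc(Br)cc21
F4 | step 2 | 6-bromo-3-(4,4,5,5-tetramethyl-1,3,2-dioxaborolan-2-yl)-1-(triisopropylsilyl)-1H-indole | CC(C)[Si](C(C)C)(C(C)C)n1cc(B3OC(C)(C)C(C)(C)O3)c2ccc(Br)cc21
F5 | step 4 | di-tert-butyl 6,6'-dibromo-1H,1'H-[3,3'-biindole]-1,1'-dicarboxylate | CC(C)(C)OC(=O)n1cc(-c2cn(C(=O)OC(C)(C)C)c3cc(Br)ccc23)c2ccc(Br)cc21
F6 | step 4 | di-tert-butyl 2,2',6,6'-tetrabromo-1H,1'H-[3,3'-biindole]-1,1'-dicarboxylate | CC(C)(C)OC(=O)n1c(Br)c(-c2c(Br)n(C(=O)OC(C)(C)C)c3cc(Br)ccc23)c2ccc(Br)cc21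
F7 | step 1 | 1H-indole | c1ccc2[nH]ccc2c1
F8 | step 1 | 1-(triisopropylsilyl)-1H-indole | CC(C)[Si](C(C)C)(C(C)C)n1ccc2ccccc21
F9 | step 1 | 3-bromo-1-(triisopropylsilyl)-1H-indole | CC(C)[Si](C(C)C)(C(C)C)n1cc(Br)c2ccccc21
F10 | step 1 | 3-(4,4,5,5-tetramethyl-1,3,2-dioxaborolan-2-yl)-1-(triisopropylsilyl)-1H-indole | CC(C)[Si](C(C)C)(C(C)C)n1cc(B3OC(C)(C)C(C)(C)O3)c2ccccc21
A1 | alternative 1 | racemic (3S,3'S)-6,6'-dibromo-3,3'-bioxindole | O=C1Nc2cc(Br)ccc2[C@@H]1[C@@H]1C(=O)Nc2cc(Br)ccc21
A2 | alternative 1 | (E)-2,2'-diamino-4,4'-dibromostilbene | Nc1cc(Br)ccc1/C=C/c1ccc(Br)cc1N
A3 | alternative 2 | 6,6'-dibromo-2,2'-bis(trimethylsilyl)-1H,1'H-3,3'-biindole | C[Si](C)(C)c1[nH]c2cc(Br)ccc2c1-c1c([Si](C)(C)C)[nH]c2cc(Br)ccc12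
A4 | alternative 2 | 5-bromo-2-iodoaniline | Nc1cc(Br)ccc1I
A5 | alternative 2 | 1,4-bis(trimethylsilyl)buta-1,3-diyne | C[Si](C)(C)C#CC#C[Si](C)(C)C
A6 | alternative 3 | 6,6'-dibromo-1,1'-bis(trifluoroacetyl)-3,3'-biindole | O=C(n1cc(-c2cn(C(=O)C(F)(F)F)c3cc(Br)ccc23)c2ccc(Br)cc21)C(F)(F)F
A7 | alternative 3 | 1,4-bis[N-(3-bromophenyl)-2,2,2-trifluoroacetamido]butane-2,3-dione | O=C(CN(C(=O)C(F)(F)F)c1cccc(Br)c1)C(=O)CN(C(=O)C(F)(F)F)c1cccc(Br)c1
A8 | alternative 3 | 3-bromoaniline | Nc1cccc(Br)c1
A9 | alternative 3 | 1,4-dibromobutane-2,3-dione | O=C(CBr)C(=O)CBr
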